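**Strategy**

Ring numbering: C1 is the carbonyl between C2 (OMe) and the chain-bearing C6; C4 is the other carbonyl, C5 carries the methyl. Everything rests on cutting the bond between the benzylic carbon on C6 and the next chain carbon. The oxygen on C1 lies ortho to C6; as an O-Boc group on a salicylaldehyde it turns the union into a one-flask reductive alkylation: the all-syn tetramethyl C16 alkylmagnesium chloride (from iterative Matteson homologation) adds to the formyl carbon, the alkoxide takes over the Boc group and expels it, giving an ortho-quinone methide (C1=O, exocyclic C6=C) that borohydride reduces to the free 2-alkylphenol. Fremy oxidation at C4 completes the quinone.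

Key step: step 12

Remark on the chemistry: (S)-1-bromo-2-methylbutane, (R,R)-DICHED and 7-chlorohept-1-yne are taken as catalogue chemicals; (R,R)-DICHED boronic esters are taken to give (αS)-chloro boronic esters with LiCHCl2/ZnCl2 (the sense known for C2-symmetric (R,R)-diol boronates), and the configuration of 8 would be confirmed before the sequence is continued.

**Route**

Step 1
Reactants: 1 (S)-1-bromo-2-methylbutane
Product: 4 (4R,5R)-4,5-dicyclohexyl-2-[(2R)-2-methylbutyl]-1,3,2-dioxaborolane, via Grignard reagent 2 (not isolated), via boronic acid 3 (not isolated)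
Conditions: Mg, THF; B(OMe)3, −78 °C → rt; aq. HCl; (R,R)-DICHED, MgSO4, Et2O, rt
Reagents that add atoms: trimethyl borate, COB(OC)OC; (1R,2R)-1,2-dicyclohexylethane-1,2-diol, O[C@H](C1CCCCC1)[C@H](O)C1CCCCC1
Why: Grignard formation, borylation and diol esterification take place at the primary carbon and at boron, so the chiral-pool methyl centre (C15 of the final side chain) is untouched, the R descriptor arising only from the changed CIP priorities.

Step 2
Reactants: 4 (4R,5R)-4,5-dicyclohexyl-2-[(2R)-2-methylbutyl]-1,3,2-dioxaborolane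
Product: 8 (4R,5R)-4,5-dicyclohexyl-2-[(2S,4S)-4-methylhexan-2-yl]-1,3,2-dioxaborolane, via dichloromethylborate 5 (not isolated), via chloro boronic ester 6 (not isolated), via methylborate 7 (not isolated)
Conditions: CH2Cl2, n-BuLi, THF, −100 °C; 4; ZnCl2, −100 °C → rt; then MeMgBr (excess), −78 °C → rt
Reagents that add atoms: dichloromethane, ClCCl; methylmagnesium bromide, C[Mg]Br
Why: Matteson asymmetric homologation, in which (dichloromethyl)lithium adds to boron, the ZnCl2-promoted 1,2-shift of the alkyl group displaces the chloride selected by the C2-symmetric (R,R)-DICHED ligand to give the (αS)-chloride, and the methyl group of the methylborate then migrates with inversion at carbon, so that the auxiliary sets the new boron-bearing centre (C13 of the final side chain) syn to the existing methyl centre.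

Step 3
Reactants: 8 (4R,5R)-4,5-dicyclohexyl-2-[(2S,4S)-4-methylhexan-2-yl]-1,3,2-dioxaborolane
Product: 10 (4R,5R)-4,5-dicyclohexyl-2-[(2R,4S)-2,4-dimethylhexyl]-1,3,2-dioxaborolane, via chloromethylborate 9 (not isolated)
Conditions: BrCH2Cl, n-BuLi, THF, −78 °C → rt
Reagents that add atoms: bromochloromethane, ClCBr
Why: Matteson CH2 homologation, in which chloromethyllithium made in the presence of 8 adds to boron and the secondary alkyl group migrates to the CH2 carbon with loss of chloride and retention at the migrating stereocentre.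

Step 4
Reactants: 10 (4R,5R)-4,5-dicyclohexyl-2-[(2R,4S)-2,4-dimethylhexyl]-1,3,2-dioxaborolane
Product: 14 (4R,5R)-4,5-dicyclohexyl-2-[(2S,4R,6S)-4,6-dimethyloctan-2-yl]-1,3,2-dioxaborolane, via dichloromethylborate 11 (not isolated), via chloro boronic ester 12 (not isolated), via methylborate 13 (not isolated)
Conditions: CH2Cl2, n-BuLi, THF, −100 °C; 10; ZnCl2, −100 °C → rt; then MeMgBr (excess), −78 °C → rt
Reagents that add atoms: dichloromethane, ClCCl; methylmagnesium bromide, C[Mg]Br
Why: Second Matteson asymmetric homologation under control of the same (R,R)-DICHED ligand (auxiliary-directed chloride displacement, then methyl migration with inversion), which sets the third methyl centre (C11 of the final side chain) syn to the first two.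

Step 5
Reactants: 14 (4R,5R)-4,5-dicyclohexyl-2-[(2S,4R,6S)-4,6-dimethyloctan-2-yl]-1,3,2-dioxaborolane
Product: 16 (4R,5R)-4,5-dicyclohexyl-2-[(2R,4R,6S)-2,4,6-trimethyloctyl]-1,3,2-dioxaborolane, via chloromethylborate 15 (not isolated)
Conditions: BrCH2Cl, n-BuLi, THF, −78 °C → rt
Reagents that add atoms: bromochloromethane, ClCBr
Why: Matteson CH2 homologation inserting the next methylene with retention at the migrating carbon, no stereocentre being formed.

Step 6
Reactants: 16 (4R,5R)-4,5-dicyclohexyl-2-[(2R,4R,6S)-2,4,6-trimethyloctyl]-1,3,2-dioxaborolane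
Product: 20 (4R,5R)-4,5-dicyclohexyl-2-[(2S,4R,6S,8S)-4,6,8-trimethyldecan-2-yl]-1,3,2-dioxaborolane, via dichloromethylborate 17 (not isolated), via chloro boronic ester 18 (not isolated), via methylborate 19 (not isolated)
Conditions: CH2Cl2, n-BuLi, THF, −100 °C; 16; ZnCl2, −100 °C → rt; then MeMgBr (excess), −78 °C → rt
Reagents that add atoms: dichloromethane, ClCCl; methylmagnesium bromide, C[Mg]Br
Why: Third Matteson asymmetric homologation with the same auxiliary, which sets the fourth methyl centre (C9 of the final side chain) syn to the others by the same chloride displacement and inversion sequence.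

Step 7
Reactants: 21 7-chlorohept-1-yne
Product: 23 (E)-7-chloro-1-iodohept-1-ene, via alkenylalane 22 (not isolated)
Conditions: DIBAL-H, hexane, 50 °C; I2, THF, −78 °C → rt
Reagents that add atoms: iodine, II
Why: Syn-hydroalumination of the terminal alkyne places aluminium on the terminal carbon and iodinolysis of the alkenyl–Al bond proceeds with retention to the (E)-iodide, the primary chloride being inert to DIBAL-H.

Step 8
Reactants: 20 (4R,5R)-4,5-dicyclohexyl-2-[(2S,4R,6S,8S)-4,6,8-trimethyldecan-2-yl]-1,3,2-dioxaborolane; 23 (E)-7-chloro-1-iodohept-1-ene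
Product: 27 (6Z,8S,10S,12S,14S)-1-chloro-8,10,12,14-tetramethylhexadec-6-ene, via alkenyllithium 24 (not isolated), via boronate complex 25 (not isolated), via iodo boronic ester 26 (not isolated)
Conditions: 23, t-BuLi, THF, −78 °C; then 20; I2, MeOH, −78 °C; NaOMe, MeOH, → rt
Reagents that add atoms: none
Why: Zweifel olefination, in which iodine triggers 1,2-migration of the secondary alkyl group from boron to the alkenyl carbon with retention at the migrating stereocentre and methoxide-induced anti-elimination from the β-iodo boronic ester gives the Z-alkene, whose geometry is irrelevant after step 9.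

Step 9
Reactants: 27 (6Z,8S,10S,12S,14S)-1-chloro-8,10,12,14-tetramethylhexadec-6-ene
Product: 28 (8R,10R,12S,14S)-1-chloro-8,10,12,14-tetramethylhexadecane
Conditions: H2 (1 atm), PtO2, EtOAc, rt
Reagents that add atoms: none
Why: Heterogeneous hydrogenation of the disubstituted alkene, with platinum chosen over palladium because it causes little double-bond migration toward the allylic methyl stereocentre and leaves the primary C–Cl bond intact.

Step 10
Reactants: 29 2-methoxy-5-methylphenol
Product: 30 2-hydroxy-3-methoxy-6-methylbenzaldehyde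
Conditions: MgCl2, Et3N, (CH2O)n, THF, reflux
Reagents that add atoms: paraformaldehyde (as formaldehyde), C=O
Why: Casnati–Skattebøl ortho-formylation, in which formaldehyde is delivered within the magnesium phenoxide chelate to the only free ortho carbon and a second formaldehyde oxidises the hydroxymethyl stage by hydride transfer, the para position staying untouched.

Step 11
Reactants: 30 2-hydroxy-3-methoxy-6-methylbenzaldehyde
Product: 31 tert-butyl (2-formyl-6-methoxy-3-methylphenyl) carbonate
Conditions: Boc2O, i-Pr2NEt, cat. DMAP, CH2Cl2, rt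
Reagents that add atoms: di-tert-butyl dicarbonate, CC(C)(C)OC(=O)OC(=O)OC(C)(C)C
Why: DMAP-catalysed O-acylation of the phenol gives the aryl tert-butyl carbonate that serves as the internal trigger of step 12.

Step 12
Reactants: 28 (8R,10R,12S,14S)-1-chloro-8,10,12,14-tetramethylhexadecane; 31 tert-butyl (2-formyl-6-methoxy-3-methylphenyl) carbonate
Product: 35 6-methoxy-3-methyl-2-[(9R,11R,13S,15S)-9,11,13,15-tetramethylheptadecyl]phenol, via Grignard reagent 32 (not isolated), via magnesium alkoxide 33 (not isolated), via quinone methide 34 (not isolated)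
Conditions: 28, Mg, cat. BrCH2CH2Br, THF, reflux; then 31, THF, −78 °C; LiBH4, −78 °C → rt; aq. NH4Cl
Reagents that add atoms: none
Why: The primary alkylmagnesium chloride 32 adds to the formyl carbon of 31 at −78 °C (Grignard 1,2-addition) and thereby forms the bond between the benzylic carbon and the chain; the magnesium alkoxide 33 then attacks the neighbouring aryl carbonate through a six-membered transition state, the Boc group moves to the benzylic oxygen and the freed phenoxide expels tert-butyl carbonate to give the ortho-quinone methide 34. Borohydride adds to the exocyclic carbon of 34 (1,4-reduction) and rearomatisation delivers the phenol, so the aldehyde oxygen is removed without a separate deoxygenation step. The closest known reaction types are the one-pot o-quinone methide cascade of O-Boc salicylaldehydes with an organometallic followed by a second nucleophile, and the borohydride reduction of such aldehydes to ortho-alkylphenols. No ring is closed and no stereocentre is created, since the carbinol centre of 33 is erased in 34 and the four methyl-bearing centres lie far from the reacting carbon. The selectivity needed is addition to the aldehyde and not to the carbonate, secured by the low temperature and the hindered tert-butyl carbonate, and hydride capture of 34 ahead of its 1,5-hydrogen shift or self-addition, secured by having the hydride in the flask before the mixture is warmed.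

Step 13
Reactants: 35 6-methoxy-3-methyl-2-[(9R,11R,13S,15S)-9,11,13,15-tetramethylheptadecyl]phenol
Product: 36 5-methoxy-2-methyl-3-[(9R,11R,13S,15S)-9,11,13,15-tetramethylheptadecyl]cyclohexa-2,5-diene-1,4-dione
Conditions: Fremy's salt, KH2PO4, acetone/H2O, rt
Reagents that add atoms: potassium nitrosodisulfonate (Fremy's salt), [K+].[K+].[O]N(S(=O)(=O)[O-])S(=O)(=O)[O-]
Why: Teuber oxidation, in which the phenoxyl radical is trapped by a second nitrosodisulfonate radical at the free para carbon (C4) and loss of imidodisulfonate gives the para-quinone, as expected for a 2-methoxy-6-alkylphenol with an unsubstituted para position.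

**Compound list**

1 | (S)-1-bromo-2-methylbutane | CC[C@H](C)CBr | starting material
2 | [(2S)-2-methylbutyl]magnesium bromide | CC[C@H](C)C[Mg]Br | intermediate
3 | [(2R)-2-methylbutyl]boronic acid | CC[C@H](C)CB(O)O | intermediate
4 | (4R,5R)-4,5-dicyclohexyl-2-[(2R)-2-methylbutyl]-1,3,2-dioxaborolane | CC[C@H](C)CB1O[C@H](C2CCCCC2)[C@@H](C2CCCCC2)O1 | intermediate
5 | lithium (dichloromethyl)borate complex of 4 | [Li+].CC[C@H](C)C[B-]1(C(Cl)Cl)O[C@H](C2CCCCC2)[C@@H](C2CCCCC2)O1 | intermediate
6 | (4R,5R)-2-[(1S,3S)-1-chloro-3-methylpentyl]-4,5-dicyclohexyl-1,3,2-dioxaborolane | CC[C@H](C)C[C@@H](Cl)B1O[C@H](C2CCCCC2)[C@@H](C2CCCCC2)O1 | intermediate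
7 | bromomagnesium methylborate complex of 6 | [Mg+2].[Br-].CC[C@H](C)C[C@@H](Cl)[B-]1(C)O[C@H](C2CCCCC2)[C@@H](C2CCCCC2)O1 | intermediate
8 | (4R,5R)-4,5-dicyclohexyl-2-[(2S,4S)-4-methylhexan-2-yl]-1,3,2-dioxaborolane | CC[C@H](C)C[C@H](C)B1O[C@H](C2CCCCC2)[C@@H](C2CCCCC2)O1 | intermediate
9 | lithium (chloromethyl)borate complex of 8 | [Li+].CC[C@H](C)C[C@H](C)[B-]1(CCl)O[C@H](C2CCCCC2)[C@@H](C2CCCCC2)O1 | intermediate
10 | (4R,5R)-4,5-dicyclohexyl-2-[(2R,4S)-2,4-dimethylhexyl]-1,3,2-dioxaborolane | CC[C@H](C)C[C@H](C)CB1O[C@H](C2CCCCC2)[C@@H](C2CCCCC2)O1 | intermediate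
11 | lithium (dichloromethyl)borate complex of 10 | [Li+].CC[C@H](C)C[C@H](C)C[B-]1(C(Cl)Cl)O[C@H](C2CCCCC2)[C@@H](C2CCCCC2)O1 | intermediate
12 | (4R,5R)-2-[(1S,3S,5S)-1-chloro-3,5-dimethylheptyl]-4,5-dicyclohexyl-1,3,2-dioxaborolane | CC[C@H](C)C[C@H](C)C[C@@H](Cl)B1O[C@H](C2CCCCC2)[C@@H](C2CCCCC2)O1 | intermediate
13 | bromomagnesium methylborate complex of 12 | [Mg+2].[Br-].CC[C@H](C)C[C@H](C)C[C@@H](Cl)[B-]1(C)O[C@H](C2CCCCC2)[C@@H](C2CCCCC2)O1 | intermediate
14 | (4R,5R)-4,5-dicyclohexyl-2-[(2S,4R,6S)-4,6-dimethyloctan-2-yl]-1,3,2-dioxaborolane | CC[C@H](C)C[C@H](C)C[C@H](C)B1O[C@H](C2CCCCC2)[C@@H](C2CCCCC2)O1 | intermediate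
15 | lithium (chloromethyl)borate complex of 14 | [Li+].CC[C@H](C)C[C@H](C)C[C@H](C)[B-]1(CCl)O[C@H](C2CCCCC2)[C@@H](C2CCCCC2)O1 | intermediate
16 | (4R,5R)-4,5-dicyclohexyl-2-[(2R,4R,6S)-2,4,6-trimethyloctyl]-1,3,2-dioxaborolane | CC[C@H](C)C[C@H](C)C[C@H](C)CB1O[C@H](C2CCCCC2)[C@@H](C2CCCCC2)O1 | intermediate
17 | lithium (dichloromethyl)borate complex of 16 | [Li+].CC[C@H](C)C[C@H](C)C[C@H](C)C[B-]1(C(Cl)Cl)O[C@H](C2CCCCC2)[C@@H](C2CCCCC2)O1 | intermediate
18 | (4R,5R)-2-[(1S,3S,5S,7S)-1-chloro-3,5,7-trimethylnonyl]-4,5-dicyclohexyl-1,3,2-dioxaborolane | CC[C@H](C)C[C@H](C)C[C@H](C)C[C@@H](Cl)B1O[C@H](C2CCCCC2)[C@@H](C2CCCCC2)O1 | intermediate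
19 | bromomagnesium methylborate complex of 18 | [Mg+2].[Br-].CC[C@H](C)C[C@H](C)C[C@H](C)C[C@@H](Cl)[B-]1(C)O[C@H](C2CCCCC2)[C@@H](C2CCCCC2)O1 | intermediate
20 | (4R,5R)-4,5-dicyclohexyl-2-[(2S,4R,6S,8S)-4,6,8-trimethyldecan-2-yl]-1,3,2-dioxaborolane | CC[C@H](C)C[C@H](C)C[C@H](C)C[C@H](C)B1O[C@H](C2CCCCC2)[C@@H](C2CCCCC2)O1 | intermediate
21 | 7-chlorohept-1-yne | C#CCCCCCCl | starting material
22 | (E)-(7-chlorohept-1-en-1-yl)diisobutylalane | CC(C)C[Al](CC(C)C)/C=C/CCCCCCl | intermediate
23 | (E)-7-chloro-1-iodohept-1-ene | ClCCCCC/C=C/I | intermediate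
24 | (E)-7-chlorohept-1-en-1-yllithium | [Li]/C=C/CCCCCCl | intermediate
25 | lithium [(E)-7-chlorohept-1-en-1-yl]borate complex of 20 | [Li+].CC[C@H](C)C[C@H](C)C[C@H](C)C[C@H](C)[B-]1(/C=C/CCCCCCl)O[C@H](C2CCCCC2)[C@@H](C2CCCCC2)O1 | intermediate
26 | (4R,5R)-2-{7-chloro-2-iodo-1-[(2S,4S,6S,8S)-4,6,8-trimethyldecan-2-yl]heptyl}-4,5-dicyclohexyl-1,3,2-dioxaborolane (the two transient centres C1 and C2 of the heptyl group not assigned) | CC[C@H](C)C[C@H](C)C[C@H](C)C[C@H](C)C(B1O[C@H](C2CCCCC2)[C@@H](C2CCCCC2)O1)C(I)CCCCCCl | intermediate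
27 | (6Z,8S,10S,12S,14S)-1-chloro-8,10,12,14-tetramethylhexadec-6-ene | CC[C@H](C)C[C@H](C)C[C@H](C)C[C@H](C)/C=C\CCCCCCl | intermediate
28 | (8R,10R,12S,14S)-1-chloro-8,10,12,14-tetramethylhexadecane | CC[C@H](C)C[C@H](C)C[C@H](C)C[C@H](C)CCCCCCCCl | intermediate
29 | 2-methoxy-5-methylphenol | COc1ccc(C)cc1O | starting material
30 | 2-hydroxy-3-methoxy-6-methylbenzaldehyde | COc1ccc(C)c(C=O)c1O | intermediate
31 | tert-butyl (2-formyl-6-methoxy-3-methylphenyl) carbonate | COc1ccc(C)c(C=O)c1OC(=O)OC(C)(C)C | intermediate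
32 | [(8R,10R,12S,14S)-8,10,12,14-tetramethylhexadecyl]magnesium chloride | CC[C@H](C)C[C@H](C)C[C@H](C)C[C@H](C)CCCCCCC[Mg]Cl | intermediate
33 | chloromagnesium alkoxide of tert-butyl {2-[(9R,11R,13S,15S)-1-hydroxy-9,11,13,15-tetramethylheptadecyl]-6-methoxy-3-methylphenyl} carbonate (both C1 epimers) | CC[C@H](C)C[C@H](C)C[C@H](C)C[C@H](C)CCCCCCCC(O[Mg]Cl)c1c(C)ccc(OC)c1OC(=O)OC(C)(C)C | intermediate
34 | 2-methoxy-5-methyl-6-[(9R,11R,13S,15S)-9,11,13,15-tetramethylheptadecylidene]cyclohexa-2,4-dien-1-one (E/Z not fixed) | CC[C@H](C)C[C@H](C)C[C@H](C)C[C@H](C)CCCCCCCC=C1C(C)=CC=C(OC)C1=O | intermediate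
35 | 6-methoxy-3-methyl-2-[(9R,11R,13S,15S)-9,11,13,15-tetramethylheptadecyl]phenol | CC[C@H](C)C[C@H](C)C[C@H](C)C[C@H](C)CCCCCCCCc1c(C)ccc(OC)c1O | intermediate
36 | 5-methoxy-2-methyl-3-[(9R,11R,13S,15S)-9,11,13,15-tetramethylheptadecyl]cyclohexa-2,5-diene-1,4-dione | CC[C@H](C)C[C@H](C)C[C@H](C)C[C@H](C)CCCCCCCCC1=C(C)C(=O)C=C(OC)C1=O | target

**Step count**

Total steps: 13. Longest linear sequence: 10 steps (steps 1–6, 8, 9, 12, 13).

**Steps most likely to fail, with fallbacks**

Step 12. The two ortho substituents may slow the Grignard addition enough for attack on the carbonate to compete. The alkylidene quinone methide may also undergo a 1,5-hydrogen shift to an alkenylphenol, or add to itself, before hydride reaches it. The fallback sets out from 28 and 30 and comes back at 35. Aldehyde 30 is deprotonated with NaH (THF, 0 °C) to sodium 2-formyl-6-methoxy-3-methylphenolate F1. Grignard reagent 32, made from 28 as in step 12, is added to give 2-[(9R,11R,13S,15S)-1-hydroxy-9,11,13,15-tetramethylheptadecyl]-6-methoxy-3-methylphenol F2 as a mixture of carbinol epimers. Ionic hydrogenation (Et3SiH, TFA, CH2Cl2, 0 °C) then removes the benzylic hydroxyl and should give 35.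

Step 8. Borate formation at the hindered secondary boron may be incomplete. The organolithium or methoxide may also attack the primary chloride, and iodination may proceed without clean migration. The fallback sets out from 20 and comes back at 28, so step 9 is bypassed as well. Matteson homologation of 20 (BrCH2Cl, n-BuLi, THF, −78 °C → rt) should give (4R,5R)-4,5-dicyclohexyl-2-[(2R,4R,6S,8S)-2,4,6,8-tetramethyldecyl]-1,3,2-dioxaborolane F3. This is oxidised in the same flask (NaOH, H2O2) to (2S,4S,6S,8S)-2,4,6,8-tetramethyldecan-1-ol F4. Tosylation (TsCl, pyridine) gives (2S,4S,6S,8S)-2,4,6,8-tetramethyldecyl 4-methylbenzenesulfonate F5. Copper-catalysed sp3–sp3 coupling (cat. Li2CuCl4, THF, −20 °C → rt) with 6-chlorohexylmagnesium bromide F6, prepared from 1-bromo-6-chlorohexane and Mg, should deliver 28.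

Step 10. Formylation may stall because the only free ortho carbon is flanked by the methyl group and the methoxy oxygen ties up magnesium. Methoxymethyl ether formation and diarylmethane condensation may then take over. The fallback sets out from 29 and comes back at 30. Boron-templated ortho-hydroxymethylation (PhB(OH)2, paraformaldehyde, cat. propionic acid, toluene, reflux with water removal) should give 8-methoxy-5-methyl-2-phenyl-4H-1,3,2-benzodioxaborinine F7. Oxidative release (H2O2, THF) gives 2-(hydroxymethyl)-6-methoxy-3-methylphenol F8. Selective benzylic oxidation (MnO2, CH2Cl2) then gives 30.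

**Further compounds**

F1 | step 12 | sodium 2-formyl-6-methoxy-3-methylphenolate | [Na+].COc1ccc(C)c(C=O)c1[O-]
F2 | step 12 | 2-[(9R,11R,13S,15S)-1-hydroxy-9,11,13,15-tetramethylheptadecyl]-6-methoxy-3-methylphenol (both C1 epimers) | CC[C@H](C)C[C@H](C)C[C@H](C)C[C@H](C)CCCCCCCC(O)c1c(C)ccc(OC)c1O
F3 | step 8 | (4R,5R)-4,5-dicyclohexyl-2-[(2R,4R,6S,8S)-2,4,6,8-tetramethyldecyl]-1,3,2-dioxaborolane | CC[C@H](C)C[C@H](C)C[C@H](C)C[C@H](C)CB1O[C@H](C2CCCCC2)[C@@H](C2CCCCC2)O1
F4 | step 8 | (2S,4S,6S,8S)-2,4,6,8-tetramethyldecan-1-ol | CC[C@H](C)C[C@H](C)C[C@H](C)C[C@H](C)CO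
F5 | step 8 | (2S,4S,6S,8S)-2,4,6,8-tetramethyldecyl 4-methylbenzenesulfonate | CC[C@H](C)C[C@H](C)C[C@H](C)C[C@H](C)COS(=O)(=O)c1ccc(C)cc1
F6 | step 8 | 6-chlorohexylmagnesium bromide | ClCCCCCC[Mg]Br
F7 | step 10 | 8-methoxy-5-methyl-2-phenyl-4H-1,3,2-benzodioxaborinine | COc1ccc(C)c2COB(c3ccccc3)Oc12
F8 | step 10 | 2-(hydroxymethyl)-6-methoxy-3-methylphenol | COc1ccc(C)c(CO)c1O
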